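## Retrosynthetic overview

1. Target ⇒ acyclic (3S,6E,10S,14S)-10,11-epoxy-1,6-diene by one Ti(III)-catalysed radical formal [3+2]: epoxide homolysis, 6-endo C6–C11 bond formation (carbocycle first), then C7–O closure (oxygen bridge second), all in the same step.
2. Tertiary vinyl carbinol ⇒ E-allylic carbonate (Cu-catalysed enantioselective boryl SN2′, then oxidation); C5–C6 ⇒ B-alkyl Suzuki coupling of a dienol-derived borane with an E-vinyl iodide.
3. 10,11-Epoxide ⇒ Shi epoxidation while C6=C7 is still masked as the vinyl iodide; C10=C11 ⇒ cross-metathesis.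
4. CHBr–CMe2Cl ⇒ catalytic enantioselective bromochlorination of prenol, then triflate/methallyl-Grignard coupling; vinyl iodide ⇒ carboalumination of hex-1-en-5-yne.

Assumption: compounds 1, 4 (as THF solution), 6 and 10 are purchased; the C10=C11 E/Z mixture (and hence the C11 epoxide epimers) is carried forward because C11 becomes a planar radical in the last step.

## Route

**Step 1**
Reactants: 1, 3-methylbut-2-en-1-ol (prenol)
Product: 2, (S)-2-bromo-3-chloro-3-methylbutan-1-ol
Conditions: NBS, ClTi(OiPr)3, chiral tridentate Schiff-base ligand (20 mol %, antipode giving 2S), hexanes, −20 °C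
Reagents that add atoms: N-bromosuccinimide, O=C1CCC(=O)N1Br; chlorotitanium triisopropoxide, CC(C)O[Ti](Cl)(OC(C)C)OC(C)C
Why: Ti/Schiff-base-catalysed enantioselective bromochlorination of an allylic alcohol (Burns-type), in which Ti-bound chloride opens the ligand-shielded bromonium ion at the tertiary carbon, so the CHBr centre (future C14, S) is set by catalyst control.

**Step 2**
Reactants: 2, (S)-2-bromo-3-chloro-3-methylbutan-1-ol
Product: 3, (S)-2-bromo-3-chloro-3-methylbutyl trifluoromethanesulfonate
Conditions: Tf2O, 2,6-lutidine, CH2Cl2, −78 °C; used crude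
Reagents that add atoms: triflic anhydride, O=S(=O)(OS(=O)(=O)C(F)(F)F)C(F)(F)F
Why: Standard O-triflation of a primary alcohol; the β-bromine retards ionisation and the stereocentre is not touched.

**Step 3**
Reactants: 3, (S)-2-bromo-3-chloro-3-methylbutyl triflate; 4, 2-methylallylmagnesium chloride
Product: 5, (S)-5-bromo-6-chloro-2,6-dimethylhept-1-ene
Conditions: 4 (1.5 equiv), CuI (10 mol %), THF/Et2O, −78 → −40 °C
Reagents that add atoms: none (4 is the carbon source)
Why: Cu-catalysed sp3–sp3 coupling of a primary triflate with an allylic Grignard (Kochi-type), which is fast enough at −78 °C to outrun E2 and halogen–metal exchange; methallyl is symmetric so there is no α/γ issue, and the stereocentre is a spectator.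

**Step 4**
Reactants: 6, hex-1-en-5-yne
Product: 7, (E)-1-iodo-2-methylhexa-1,5-diene
Conditions: Me3Al, Cp2ZrCl2 (20 mol %), CH2Cl2, 0 °C → rt; then I2, THF, −30 → 0 °C
Reagents that add atoms: trimethylaluminium, C[Al](C)C; iodine, II
Why: Negishi Zr-catalysed carboalumination adds Me–Al syn across the terminal alkyne (Me internal) and iodinolysis proceeds with retention, giving the E-trisubstituted vinyl iodide; the isolated alkene is inert.

**Step 5**
Reactants: 5, (S)-5-bromo-6-chloro-2,6-dimethylhept-1-ene; 7, (E)-1-iodo-2-methylhexa-1,5-diene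
Product: 8, (1E,5E,9S)-9-bromo-10-chloro-1-iodo-2,6,10-trimethylundeca-1,5-diene (about 3:1 with the 5Z isomer)
Conditions: Hoveyda–Grubbs II (7 mol %), 7 (2.5 equiv), CH2Cl2, 40 °C
Reagents that add atoms: none
Why: Olefin cross-metathesis of a terminal alkene with a 1,1-disubstituted alkene gives the trisubstituted C10=C11 alkene, while the hindered iodoalkene does not engage.

**Step 6**
Reactants: 8, (1E,5E/Z,9S)-9-bromo-10-chloro-1-iodo-2,6,10-trimethylundeca-1,5-diene
Product: 9, (2S,3S)-2-[(S)-3-bromo-4-chloro-4-methylpentyl]-3-[(E)-4-iodo-3-methylbut-3-en-1-yl]-2-methyloxirane (minor 2R epimer from the 5Z alkene; same 3S)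
Conditions: ent-Shi ketone (L-fructose-derived, 0.3 equiv), Oxone, K2CO3, Bu4NHSO4, MeCN/DMM/aq. borate buffer (pH 10.5), 0 °C
Reagents that add atoms: Oxone (potassium peroxymonosulfate), [K+].[O-]S(=O)(=O)OO
Why: Shi asymmetric epoxidation, in which the electrophilic dioxirane selects the trialkyl alkene over the electron-poor iodoalkene and the spiro transition state fixes the face at the CH carbon (C10, S) for both alkene isomers.

**Step 7**
Reactants: 10, (E)-3-methylpent-2-en-4-yn-1-ol
Product: 11, (E)-3-methylpenta-2,4-dien-1-ol
Conditions: H2 (1 atm), Lindlar catalyst, quinoline, EtOAc/hexane, rt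
Reagents that add atoms: none
Why: Lindlar semi-hydrogenation of the terminal alkyne to a vinyl group; the E-trisubstituted alkene is untouched.

**Step 8**
Reactants: 11, (E)-3-methylpenta-2,4-dien-1-ol; 9, the epoxy vinyl iodide
Product: 12, (2E,6E,10S,11S,14S)-14-bromo-15-chloro-10,11-epoxy-3,7,11,15-tetramethylhexadeca-2,6-dien-1-ol (plus minor 11R epimer)
Conditions: 11, 9-BBN-H (2.2 equiv), THF, 0 °C → rt; then 9, Pd(dppf)Cl2 (5 mol %), AsPh3, Cs2CO3, DMF/H2O, rt
Reagents that add atoms: none (9-BBN-H delivers only H to the product)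
Why: B-alkyl Suzuki–Miyaura coupling, in which 9-BBN (first equivalent caps the OH) adds anti-Markovnikov to the terminal vinyl of the diene and Pd couples the sp3 borane to the vinyl iodide with retention of E geometry; the epoxide, secondary bromide and tertiary chloride are inert to Pd(0)/Cs2CO3 at rt.

**Step 9**
Reactants: 12, the C20 epoxy dienol
Product: 13, (2E,6E,10S,11S,14S)-14-bromo-15-chloro-10,11-epoxy-3,7,11,15-tetramethylhexadeca-2,6-dien-1-yl methyl carbonate
Conditions: ClCO2Me, pyridine, DMAP (cat.), CH2Cl2, 0 °C
Reagents that add atoms: methyl chloroformate, COC(=O)Cl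
Why: Simple O-acylation to install the leaving group for allylic substitution.

**Step 10**
Reactants: 13, the allylic methyl carbonate
Product: 14, (3S,6E,10S,11S,14S)-14-bromo-15-chloro-10,11-epoxy-3,7,11,15-tetramethylhexadeca-1,6-dien-3-ol (plus minor 11R epimer)
Conditions: B2pin2, chiral NHC–Cu (imidazolinium salt 6 mol %, Cu(OTf)2 5 mol %, NaOMe; antipode giving 3S), DME, −50 → −30 °C; then NaBO3·4H2O, THF/H2O, rt
Reagents that add atoms: sodium perborate (supplies the OH oxygen), [Na+].[O-]OB=O; bis(pinacolato)diboron (boron is transient), CC1(C)OB(OC1(C)C)B1OC(C)(C)C(C)(C)O1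
Why: Cu-catalysed enantioselective allylic boryl substitution (SN2′) places Bpin on C3 with catalyst control, and stereoretentive C–B oxidation gives the (3S) tertiary vinyl carbinol without touching the epoxide or halides at low temperature.

**Step 11 (key step)**
Reactants: 14, the (3S,6E,10S,14S)-epoxy dienol
Product: 15, (S)-5-[(1R,2S,3S,4S)-3-((S)-3-bromo-4-chloro-4-methylpentyl)-1,3-dimethyl-7-oxabicyclo[2.2.1]heptan-2-yl]-3-methylpent-1-en-3-ol
Conditions: cationic titanocene(III) from Cp2Ti(OTf)2 (10 mol %) and Zn dust (20 mol %), THF (0.01 M), 25 → 50 °C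
Reagents that add atoms: none (isomerisation)
Why: Proposed new method: Ti(III) cleaves the tertiary C11–O bond of the epoxide (the 10S C–O centre is retained) to a β-titanoxy tertiary radical that adds 6-endo to C6 of the E-alkene through a chair transition state (O–Ti equatorial and anti to the forming bond, chain A equatorial because of the E geometry, the C12 chain pseudo-equatorial and the methyl pseudo-axial), and the resulting tertiary C7 radical, 1,4 to the Ti–O bond, closes the ether by homolytic substitution at oxygen with release of Ti(III), so C6, C7 and C11 are set relative to C10 in one redox-neutral step; the closest known chemistry is the Nugent–RajanBabu Ti(III) epoxypolyene 6-endo radical cyclisation combined with titanocene-catalysed radical tetrahydrofuran synthesis from epoxides and alkenes, and the C11 facial preference is expected to be only moderate (the C3 epimer is the likely by-product).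

## Compound list

1 | 3-methylbut-2-en-1-ol (prenol) | CC(C)=CCO | starting material
2 | (S)-2-bromo-3-chloro-3-methylbutan-1-ol | OC[C@H](Br)C(C)(C)Cl | intermediate
3 | (S)-2-bromo-3-chloro-3-methylbutyl triflate | O=S(=O)(OC[C@H](Br)C(C)(C)Cl)C(F)(F)F | intermediate
4 | 2-methylallylmagnesium chloride | C=C(C)C[Mg]Cl | starting material
5 | (S)-5-bromo-6-chloro-2,6-dimethylhept-1-ene | C=C(C)CC[C@H](Br)C(C)(C)Cl | intermediate
6 | hex-1-en-5-yne | C=CCCC#C | starting material
7 | (E)-1-iodo-2-methylhexa-1,5-diene | C=CCC/C(C)=C/I | intermediate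
8 | (1E,5E,9S)-9-bromo-10-chloro-1-iodo-2,6,10-trimethylundeca-1,5-diene (major isomer; 5Z minor) | I/C=C(C)/CC/C=C(\C)CC[C@H](Br)C(C)(C)Cl | intermediate
9 | (2S,3S)-2-[(S)-3-bromo-4-chloro-4-methylpentyl]-3-[(E)-4-iodo-3-methylbut-3-en-1-yl]-2-methyloxirane (major; C2 epimer minor) | I/C=C(C)/CC[C@@H]1O[C@@]1(C)CC[C@H](Br)C(C)(C)Cl | intermediate
10 | (E)-3-methylpent-2-en-4-yn-1-ol | C#C/C(C)=C/CO | starting material
11 | (E)-3-methylpenta-2,4-dien-1-ol | C=C/C(C)=C/CO | intermediate
12 | (2E,6E,10S,11S,14S)-14-bromo-15-chloro-10,11-epoxy-3,7,11,15-tetramethylhexadeca-2,6-dien-1-ol | OC/C=C(C)/CC/C=C(C)/CC[C@@H]1O[C@@]1(C)CC[C@H](Br)C(C)(C)Cl | intermediate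
13 | methyl carbonate of 12 | COC(=O)OC/C=C(C)/CC/C=C(C)/CC[C@@H]1O[C@@]1(C)CC[C@H](Br)C(C)(C)Cl | intermediate
14 | (3S,6E,10S,11S,14S)-14-bromo-15-chloro-10,11-epoxy-3,7,11,15-tetramethylhexadeca-1,6-dien-3-ol | C=C[C@@](C)(O)CC/C=C(C)/CC[C@@H]1O[C@@]1(C)CC[C@H](Br)C(C)(C)Cl | intermediate
15 | (S)-5-[(1R,2S,3S,4S)-3-((S)-3-bromo-4-chloro-4-methylpentyl)-1,3-dimethyl-7-oxabicyclo[2.2.1]heptan-2-yl]-3-methylpent-1-en-3-ol | C=C[C@@](C)(O)CC[C@H]1[C@](C)(CC[C@H](Br)C(C)(C)Cl)[C@@H]2CC[C@@]1(C)O2 | target

## Summary

Total steps: 11. Longest linear sequence: 9 (steps 1 → 2 → 3 → 5 → 6 → 8 → 9 → 10 → 11).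

Steps most likely to fail, each with a fallback that changes the approach:

1. **Step 11.** The tertiary radical may not close onto oxygen to form the strained bridge (β-H elimination to the exocyclic alkene instead), C11 facial selectivity may be low, or Ti(III)/Zn may attack the vicinal bromochloride. Fallback: split the cascade into a classical reductive Ti(III) epoxypolyene cyclisation (Cp2TiCl2 cat., Mn, collidine/TMSCl) to the 4-methylenecyclohexanol, then build the oxygen bridge separately by transannular Markovnikov hydroalkoxylation (Co(salen)/N-fluoropyridinium/silane hydrogen-atom-transfer conditions, or Hg(OTFA)2 then NaBH4).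

2. **Step 3.** The Grignard may cause E2, Br–Mg exchange or reductive dehalogenation of the β-bromo triflate. Fallback: build the carbon chain before the halogens. Couple prenyl bromide with methallyl Grignard to 2,6-dimethylhepta-1,5-diene, Shi-epoxidise the trisubstituted alkene, and convert the enantioenriched epoxide to the bromochloride stereospecifically (bromide opening to the bromohydrin, then chlorination through the neighbouring-bromine bromonium ion).

3. **Step 10.** Methoxide or Cu–Bpin may not tolerate the bromochloride, or the enantioselectivity may be poor on this substrate. Fallback: Sharpless asymmetric epoxidation of 12 with L-(+)-DET to the (2S,3S)-epoxy alcohol, oxidation to the epoxy aldehyde, and Wharton transposition with hydrazine to the (3S) vinyl carbinol.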